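**Assumption:** ring locants C1–C12 are those of the bicyclo[10.3.2] name of the target (C1 = lactone CH bridgehead, C12 = O-bearing quaternary bridgehead); catalyst enantiomers are chosen from the accepted facial models and would be swapped for their mirror images if a sense proved opposite.

## Retrosynthetic overview

1. Target ⇐ oxazaborolidine reduction of the C3 enone ⇐ Evans–Tishchenko reduction of a macrocyclic β-hydroxy enone, which sets C9 and places the acetate on O11.
2. The fourteen-membered ring is closed second, by a Nozaki–Hiyama–Kishi (NHK) coupling at C8–C9 followed by allylic oxidation.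
3. The seven-membered α-methylene lactone is closed first, by acid-triggered 7-exo opening of a Shi epoxide (C11/C12) by the C1 acrylate carboxyl.
4. C3–C4 comes from an intermolecular NHK coupling of a (Z)-bromo/(E)-iodo skipped diene, used as the enone.
5. C1, the first stereocentre, comes from a dual amine/Lewis-base cross Rauhut–Currier reaction of an achiral trienal with tert-butyl acrylate.

## Route

**Step 1**
Reactants: 1 but-2-yn-1-ol
Product: 3 (2Z)-3-bromobut-2-en-1-ol, via cyclic alkenylaluminate 2 (not isolated)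
Conditions: NaAlH2(OCH2CH2OCH3)2, THF, 0 °C to rt; then NBS, −78 to 0 °C
Reagents that add atoms: N-bromosuccinimide, O=C1CCC(=O)N1Br
Why: Alkoxide-directed trans-hydroalumination puts Al on C3 in a five-membered aluminate, and bromodealumination with retention gives the Z bromide.

**Step 2**
Reactants: 3 (2Z)-3-bromobut-2-en-1-ol
Product: 4 (2Z)-1,3-dibromobut-2-ene
Conditions: PBr3 (0.4 equiv), Et2O, 0 °C
Reagents that add atoms: phosphorus tribromide, BrP(Br)Br
Why: SN2 bromination of the primary allylic alcohol leaves the vinylic bromide and the alkene geometry untouched.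

**Step 3**
Reactants: 4 (2Z)-1,3-dibromobut-2-ene; 5 prop-1-yn-1-ylmagnesium bromide
Product: 6 (2Z)-2-bromohept-2-en-5-yne
Conditions: CuBr·SMe2 (10 mol%), THF, −30 to 0 °C
Reagents that add atoms: none
Why: Copper-catalysed alkynyl–allyl coupling occurs by SN2 at the primary allylic bromide, since the γ-carbon is fully substituted and the vinylic bromide is inert.

**Step 4**
Reactants: 6 (2Z)-2-bromohept-2-en-5-yne
Product: 8 (2Z,5E)-2-bromo-6-iodohepta-2,5-diene, via alkenylzirconocene 7 (not isolated)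
Conditions: Cp2Zr(H)Cl (2.5 equiv), THF, 50 °C; then I2, 0 °C
Reagents that add atoms: iodine, II
Why: Syn hydrozirconation of the 2-alkyne under equilibrating conditions places Zr next to the methyl group, and iodinolysis with retention gives the (E)-2-iodoalkene.

**Step 5**
Reactants: 9 pent-4-yn-1-ol; 10 allyl bromide
Product: 12 (4E)-4-methylocta-4,7-dien-1-ol, via alkenylalane 11 (not isolated)
Conditions: Me3Al (3 equiv), Cp2ZrCl2 (0.25 equiv), CH2Cl2, 0 °C to rt; then 10, Pd(PPh3)4 (3 mol%), THF, rt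
Reagents that add atoms: trimethylaluminium, C[Al](C)C
Why: Negishi syn-carboalumination followed by Pd-catalysed allylation of the alkenylalane with retention gives the E trisubstituted 1,4-diene.

**Step 6**
Reactants: 12 (4E)-4-methylocta-4,7-dien-1-ol; 13 (triphenylphosphoranylidene)acetaldehyde
Product: 15 (2E,6E)-6-methyldeca-2,6,9-trienal, via dienal 14 (not isolated)
Conditions: TEMPO (10 mol%), PhI(OAc)2, CH2Cl2, rt; then 13, 40 °C
Reagents that add atoms: none
Why: Oxoammonium oxidation to the aldehyde and in-situ Wittig reaction with the stabilised ylide give the E enal in one pot.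

**Step 7**
Reactants: 15 (2E,6E)-6-methyldeca-2,6,9-trienal; 16 tert-butyl acrylate
Product: 17 tert-butyl (3S,6E)-6-methyl-2-methylidene-3-(2-oxoethyl)deca-6,9-dienoate
Conditions: 16 (5 equiv), (R)-2-[diphenyl(trimethylsilyloxy)methyl]pyrrolidine (20 mol%), 1,4-diazabicyclo[2.2.2]octane (20 mol%), 4-nitrophenol (20 mol%), CHCl3, 0 °C to rt
Reagents that add atoms: none
Why: Proposed new method: the secondary amine turns the enal into an (E)-s-trans iminium ion whose β-carbon captures the ammonium enolate that DABCO forms reversibly from the acrylate, on the face anti to the diphenyl(silyloxy)methyl group (3S with the R catalyst); phenol-assisted proton transfer and E1cB loss of DABCO restore the acrylate, and enamine hydrolysis releases the aldehyde and the amine; the closest known reactions are iminium-catalysed Michael additions of malonates to enals and Lewis-base (Morita–Baylis–Hillman/Rauhut–Currier) activation of acrylates, whereas an intermolecular asymmetric cross Rauhut–Currier of a simple acrylate onto an unactivated aliphatic enal is not established.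

**Step 8**
Reactants: 17 tert-butyl (3S,6E)-6-methyl-2-methylidene-3-(2-oxoethyl)deca-6,9-dienoate; 8 (2Z,5E)-2-bromo-6-iodohepta-2,5-diene (1.5 equiv)
Product: 18 tert-butyl (3S,6E)-3-[(3E,6Z)-7-bromo-2-hydroxy-3-methylocta-3,6-dien-1-yl]-6-methyl-2-methylidenedeca-6,9-dienoate (both carbinol epimers)
Conditions: CrCl2 (4 equiv), NiCl2 (2 mol%), DMF/THF, rt
Reagents that add atoms: none
Why: In this NHK coupling nickel inserts into C–I much faster than into C–Br, and the alkenylchromium adds only to the aldehyde with retention of E geometry; the new carbinol is unselective and is erased in step 9.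

**Step 9**
Reactants: 18 (both carbinol epimers)
Product: 19 tert-butyl (3S,6E)-3-[(3E,6Z)-7-bromo-3-methyl-2-oxoocta-3,6-dien-1-yl]-6-methyl-2-methylidenedeca-6,9-dienoate
Conditions: Dess–Martin periodinane, NaHCO3, CH2Cl2, 0 °C to rt
Reagents that add atoms: none
Why: Dess–Martin oxidation gives the enone, which deactivates the C4=C5 alkene towards the later oxidants and removes a hydroxyl that would compete in the epoxide opening.

**Step 10**
Reactants: 19
Product: 20 tert-butyl (3S)-3-[(3E,6Z)-7-bromo-3-methyl-2-oxoocta-3,6-dien-1-yl]-2-methylidene-5-[(2R,3R)-2-methyl-3-(prop-2-en-1-yl)oxiran-2-yl]pentanoate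
Conditions: D-fructose-derived Shi ketone (30 mol%), KHSO5 (as 2KHSO5·KHSO4·K2SO4), K2CO3, Bu4NHSO4, MeCN/CH2(OMe)2/aq. Na2B4O7 buffer, 0 °C
Reagents that add atoms: potassium peroxymonosulfate, [K+].[O-]S(=O)(=O)OO
Why: In the Shi epoxidation the chiral dioxirane attacks only the electron-rich trisubstituted alkene (the others are conjugated, bromo-substituted or monosubstituted), and the spiro transition state gives the (R,R)-epoxide under catalyst control.

**Step 11**
Reactants: 20
Product: 22 (4S,7S)-4-[(3E,6Z)-7-bromo-3-methyl-2-oxoocta-3,6-dien-1-yl]-7-[(1R)-1-hydroxybut-3-en-1-yl]-7-methyl-3-methylideneoxepan-2-one, via epoxy acid 21 (not isolated)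
Conditions: CF3CO2H, CH2Cl2, 0 °C to rt
Reagents that add atoms: none
Why: Acid cleaves the tert-butyl ester and the carboxyl then opens the protonated epoxide 7-exo at the tertiary carbon with inversion (C12 becomes S) while C11 keeps its oxygen and R configuration.

**Step 12**
Reactants: 22
Product: 24 (3R)-3-hydroxy-3-[(2S,5S)-5-[(3E,6Z)-7-bromo-3-methyl-2-oxoocta-3,6-dien-1-yl]-2-methyl-6-methylidene-7-oxooxepan-2-yl]propanal, via triol 23 (not isolated)
Conditions: OsO4 (2 mol%), NaIO4 (3 equiv), 2,6-lutidine, dioxane/H2O, rt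
Reagents that add atoms: osmium tetroxide, O=[Os](=O)(=O)=O; sodium periodate, [Na+].[O-]I(=O)(=O)=O
Why: In this Lemieux–Johnson cleavage the electrophilic osmylation selects the isolated monosubstituted alkene over the carbonyl-conjugated and bromo-substituted ones, and periodate cleaves the diol to the C9 aldehyde.

**Step 13**
Reactants: 24
Product: 25 (1S,4E,7Z,11R,12S)-9,11-dihydroxy-4,8,12-trimethyl-15-methylidene-13-oxabicyclo[10.3.2]heptadeca-4,7-diene-3,14-dione (both C9 epimers)
Conditions: CrCl2 (10 equiv), NiCl2 (10 mol%), DMSO/THF, 0.003 M, rt to 45 °C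
Reagents that add atoms: none
Why: The intramolecular NHK reaction adds the (Z)-alkenylchromium to the aldehyde with retention and tolerates the free hydroxyl, ketone and lactone, closing the fourteen-membered ring at C8–C9; the C9 configuration is set in step 15.

**Step 14**
Reactants: 25 (both C9 epimers)
Product: 26 (1S,4E,7Z,11R,12S)-11-hydroxy-4,8,12-trimethyl-15-methylidene-13-oxabicyclo[10.3.2]heptadeca-4,7-diene-3,9,14-trione
Conditions: MnO2 (20 equiv), CH2Cl2, rt
Reagents that add atoms: none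
Why: MnO2 oxidises only the allylic C9 alcohol, so both epimers converge on one β-hydroxy enone and the C11 hydroxyl stays free.

**Step 15**
Reactants: 26
Product: 27 (1S,4E,7Z,9R,11R,12S)-9-hydroxy-4,8,12-trimethyl-15-methylidene-3,14-dioxo-13-oxabicyclo[10.3.2]heptadeca-4,7-dien-11-yl acetate
Conditions: SmI2 (30 mol%, premixed with CH3CHO), CH3CHO (10 equiv), THF, −10 °C
Reagents that add atoms: acetaldehyde, CC=O
Why: In the Evans–Tishchenko reduction the samarium-bound hemiacetal of O11 delivers hydride to the C9 ketone through a chair transition state, giving the 1,3-anti alcohol (9R) and leaving the acetyl group on O11; the C3 ketone has no β-hydroxyl and is untouched.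

**Step 16**
Reactants: 27
Product: 28 (1S,3R,4E,7Z,9R,11R,12S)-3,9-dihydroxy-4,8,12-trimethyl-15-methylidene-14-oxo-13-oxabicyclo[10.3.2]heptadeca-4,7-dien-11-yl acetate (target)
Conditions: (S)-2-methyl-CBS-oxazaborolidine (1 equiv), catecholborane (3 equiv), toluene/CH2Cl2, −78 °C; then MeOH, aq. NaHCO3
Reagents that add atoms: none
Why: In the Corey–Bakshi–Shibata reduction the α-methylalkenyl arm acts as the large group, so the S oxazaborolidine gives the 3R allylic alcohol by 1,2-hydride delivery; catecholborane at −78 °C leaves the acetate and α-methylene lactone alone.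

## Compound list

1 | but-2-yn-1-ol | CC#CCO | starting material
2 | sodium 2,2-bis(2-methoxyethoxy)-3-methyl-2,5-dihydro-1,2-oxaaluminol-2-uide (cyclic alkenylaluminate) | [Na+].CC1=CCO[Al-]1(OCCOC)OCCOC | intermediate
3 | (2Z)-3-bromobut-2-en-1-ol | C/C(Br)=C/CO | intermediate
4 | (2Z)-1,3-dibromobut-2-ene | C/C(Br)=C/CBr | intermediate
5 | prop-1-yn-1-ylmagnesium bromide | CC#C[Mg]Br | starting material
6 | (2Z)-2-bromohept-2-en-5-yne | C/C(Br)=C/CC#CC | intermediate
7 | chlorobis(cyclopentadienyl)[(2E,5Z)-6-bromohepta-2,5-dien-2-yl]zirconium | C/C(Br)=C/C/C=C(\C)[Zr](Cl)(C1C=CC=C1)C1C=CC=C1 | intermediate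
8 | (2Z,5E)-2-bromo-6-iodohepta-2,5-diene | C/C(Br)=C/C/C=C(\C)I | intermediate
9 | pent-4-yn-1-ol | C#CCCCO | starting material
10 | allyl bromide (3-bromoprop-1-ene) | C=CCBr | starting material
11 | dimethyl[(1E)-5-(dimethylalumanyloxy)-2-methylpent-1-en-1-yl]alumane | C[Al](C)/C=C(\C)CCCO[Al](C)C | intermediate
12 | (4E)-4-methylocta-4,7-dien-1-ol | OCCC/C(C)=C/CC=C | intermediate
13 | (triphenylphosphoranylidene)acetaldehyde | O=CC=P(c1ccccc1)(c1ccccc1)c1ccccc1 | starting material
14 | (4E)-4-methylocta-4,7-dienal | O=CCC/C(C)=C/CC=C | intermediate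
15 | (2E,6E)-6-methyldeca-2,6,9-trienal | O=C/C=C/CC/C(C)=C/CC=C | intermediate
16 | tert-butyl acrylate | C=CC(=O)OC(C)(C)C | starting material
17 | tert-butyl (3S,6E)-6-methyl-2-methylidene-3-(2-oxoethyl)deca-6,9-dienoate | C=C(C(=O)OC(C)(C)C)[C@H](CC=O)CC/C(C)=C/CC=C | intermediate
18 | tert-butyl (3S,6E)-3-[(3E,6Z)-7-bromo-2-hydroxy-3-methylocta-3,6-dien-1-yl]-6-methyl-2-methylidenedeca-6,9-dienoate (both carbinol epimers) | C=C(C(=O)OC(C)(C)C)[C@H](CC(O)/C(C)=C/C/C=C(/C)Br)CC/C(C)=C/CC=C | intermediate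
19 | tert-butyl (3S,6E)-3-[(3E,6Z)-7-bromo-3-methyl-2-oxoocta-3,6-dien-1-yl]-6-methyl-2-methylidenedeca-6,9-dienoate | C=C(C(=O)OC(C)(C)C)[C@H](CC(=O)/C(C)=C/C/C=C(/C)Br)CC/C(C)=C/CC=C | intermediate
20 | tert-butyl (3S)-3-[(3E,6Z)-7-bromo-3-methyl-2-oxoocta-3,6-dien-1-yl]-2-methylidene-5-[(2R,3R)-2-methyl-3-(prop-2-en-1-yl)oxiran-2-yl]pentanoate | C=C(C(=O)OC(C)(C)C)[C@H](CC(=O)/C(C)=C/C/C=C(/C)Br)CC[C@@]1(C)O[C@@H]1CC=C | intermediate
21 | (3S)-3-[(3E,6Z)-7-bromo-3-methyl-2-oxoocta-3,6-dien-1-yl]-2-methylidene-5-[(2R,3R)-2-methyl-3-(prop-2-en-1-yl)oxiran-2-yl]pentanoic acid | C=C(C(=O)O)[C@H](CC(=O)/C(C)=C/C/C=C(/C)Br)CC[C@@]1(C)O[C@@H]1CC=C | intermediate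
22 | (4S,7S)-4-[(3E,6Z)-7-bromo-3-methyl-2-oxoocta-3,6-dien-1-yl]-7-[(1R)-1-hydroxybut-3-en-1-yl]-7-methyl-3-methylideneoxepan-2-one | C=C1C(=O)O[C@](C)([C@H](O)CC=C)CC[C@H]1CC(=O)/C(C)=C/C/C=C(/C)Br | intermediate
23 | (4S,7S)-4-[(3E,6Z)-7-bromo-3-methyl-2-oxoocta-3,6-dien-1-yl]-7-[(1R)-1,3,4-trihydroxybutyl]-7-methyl-3-methylideneoxepan-2-one (both C3' epimers) | C=C1C(=O)O[C@](C)([C@H](O)CC(O)CO)CC[C@H]1CC(=O)/C(C)=C/C/C=C(/C)Br | intermediate
24 | (3R)-3-hydroxy-3-[(2S,5S)-5-[(3E,6Z)-7-bromo-3-methyl-2-oxoocta-3,6-dien-1-yl]-2-methyl-6-methylidene-7-oxooxepan-2-yl]propanal | C=C1C(=O)O[C@](C)([C@H](O)CC=O)CC[C@H]1CC(=O)/C(C)=C/C/C=C(/C)Br | intermediate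
25 | (1S,4E,7Z,11R,12S)-9,11-dihydroxy-4,8,12-trimethyl-15-methylidene-13-oxabicyclo[10.3.2]heptadeca-4,7-diene-3,14-dione (both C9 epimers) | C=C1C(=O)O[C@@]2(C)CC[C@H]1CC(=O)/C(C)=C/C/C=C(/C)C(O)C[C@H]2O | intermediate
26 | (1S,4E,7Z,11R,12S)-11-hydroxy-4,8,12-trimethyl-15-methylidene-13-oxabicyclo[10.3.2]heptadeca-4,7-diene-3,9,14-trione | C=C1C(=O)O[C@@]2(C)CC[C@H]1CC(=O)/C(C)=C/C/C=C(/C)C(=O)C[C@H]2O | intermediate
27 | (1S,4E,7Z,9R,11R,12S)-9-hydroxy-4,8,12-trimethyl-15-methylidene-3,14-dioxo-13-oxabicyclo[10.3.2]heptadeca-4,7-dien-11-yl acetate | C=C1C(=O)O[C@@]2(C)CC[C@H]1CC(=O)/C(C)=C/C/C=C(/C)[C@H](O)C[C@H]2OC(C)=O | intermediate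
28 | (1S,3R,4E,7Z,9R,11R,12S)-3,9-dihydroxy-4,8,12-trimethyl-15-methylidene-14-oxo-13-oxabicyclo[10.3.2]heptadeca-4,7-dien-11-yl acetate | C=C1C(=O)O[C@@]2(C)CC[C@H]1C[C@@H](O)/C(C)=C/C/C=C(/C)[C@H](O)C[C@H]2OC(C)=O | target

## Step count and risks

Total steps: 16. Longest linear sequence: 13 (steps 1–4, then 8–16, from but-2-yn-1-ol); the other branch is 12 (steps 5–16).

**Step 7 (the proposed cross Rauhut–Currier reaction).** The ammonium enolate may be too scarce, or the aldehyde may react 1,2 instead. The fallback uses known chemistry, sets out from 15 and returns at 17. The same (R)-diarylprolinol silyl ether with benzoic acid catalyses the Michael addition of tert-butyl diethylphosphonoacetate to 15. This gives tert-butyl (3S,6E)-2-(diethoxyphosphoryl)-6-methyl-3-(2-oxoethyl)deca-6,9-dienoate F1 as a mixture at C2. Horner–Wadsworth–Emmons methylenation with aqueous formaldehyde and K2CO3 in THF at 0 °C then gives 17.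

**Step 11 (one-pot ester cleavage and 7-exo epoxide opening).** The strong acid needed for the tert-butyl ester may instead cause Meinwald rearrangement or trifluoroacetate opening of the epoxide. The fallback sets out from 19 and returns at 22. The ester is cleaved before the epoxide exists, with TMSOTf/2,6-lutidine and aqueous work-up. This gives (3S,6E)-3-[(3E,6Z)-7-bromo-3-methyl-2-oxoocta-3,6-dien-1-yl]-6-methyl-2-methylidenedeca-6,9-dienoic acid F2. Shi epoxidation of its carboxylate gives epoxy acid 21, which is closed to 22 with only catalytic camphorsulfonic acid.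

**Step 13 (macrocyclising NHK with a vinylic bromide and a β-hydroxy aldehyde).** Insertion into the hindered C–Br bond may be slower than decay of the aldehyde. The fallback sets out from 22 and returns at 25. Copper-catalysed vinylic halogen exchange (CuI, NaI, trans-N,N'-dimethylcyclohexane-1,2-diamine, dioxane, 110 °C, retention of geometry) gives (4S,7S)-7-[(1R)-1-hydroxybut-3-en-1-yl]-4-[(3E,6Z)-7-iodo-3-methyl-2-oxoocta-3,6-dien-1-yl]-7-methyl-3-methylideneoxepan-2-one F3. Lemieux–Johnson cleavage as in step 12 gives (3R)-3-hydroxy-3-[(2S,5S)-5-[(3E,6Z)-7-iodo-3-methyl-2-oxoocta-3,6-dien-1-yl]-2-methyl-6-methylidene-7-oxooxepan-2-yl]propanal F4. The much more reactive iodide is then cyclised with CrCl2/NiCl2 at room temperature to 25.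

## Further compounds

F1 | step 7 | tert-butyl (3S,6E)-2-(diethoxyphosphoryl)-6-methyl-3-(2-oxoethyl)deca-6,9-dienoate (both C2 epimers) | CCOP(=O)(OCC)C(C(=O)OC(C)(C)C)[C@H](CC=O)CC/C(C)=C/CC=C
F2 | step 11 | (3S,6E)-3-[(3E,6Z)-7-bromo-3-methyl-2-oxoocta-3,6-dien-1-yl]-6-methyl-2-methylidenedeca-6,9-dienoic acid | C=C(C(=O)O)[C@H](CC(=O)/C(C)=C/C/C=C(/C)Br)CC/C(C)=C/CC=C
F3 | step 13 | (4S,7S)-7-[(1R)-1-hydroxybut-3-en-1-yl]-4-[(3E,6Z)-7-iodo-3-methyl-2-oxoocta-3,6-dien-1-yl]-7-methyl-3-methylideneoxepan-2-one | C=C1C(=O)O[C@](C)([C@H](O)CC=C)CC[C@H]1CC(=O)/C(C)=C/C/C=C(/C)I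
F4 | step 13 | (3R)-3-hydroxy-3-[(2S,5S)-5-[(3E,6Z)-7-iodo-3-methyl-2-oxoocta-3,6-dien-1-yl]-2-methyl-6-methylidene-7-oxooxepan-2-yl]propanal | C=C1C(=O)O[C@](C)([C@H](O)CC=O)CC[C@H]1CC(=O)/C(C)=C/C/C=C(/C)I
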